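**Retrosynthetic overview**
1. The strategy rests on the 4-hydroxy-2-pyranone ring: its C2, C3 and C4 together with the bridging CH2 are one arylmethylmalonyl unit, and C5 and C6 with their methyl and ethyl groups are pentan-3-one. Cutting O1–C2 and C4–C5 gives dichloride 19 and enol silane 21.
2. Dichloride 19 comes from diacid 18, made by reductive Knoevenagel condensation of aldehyde 14 with Meldrum's acid and opening of the acylal. Both phenols are acetylated before the malonyl unit is installed, so that no free ortho phenol can lactonise onto it.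
3. Aldehyde 14 comes from the (2R)-dihydrobenzofuran alcohol 9 by C7 formylation, acetylation and dehydration of the tertiary alcohol.
4. Alcohol 9 comes from the (S)-epoxide 7 by 5-exo opening with the oxygen para to the ketone; 7 comes from phloroglucinol by acylation, C-prenylation, benzylation and asymmetric epoxidation.
5. Ring order: benzene ring (bought), dihydrofuran ring (step 5), pyranone ring (step 13).

Key step: step 13

Remark: the D-fructose-derived Shi ketone is assumed, from the spiro transition-state model, to give the (R)-epoxide of an ArCH2CH=CMe2 alkene, so the L-series ketone is used to reach the (S)-epoxide.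
Remark: the double-bond geometry of enol silane 21 is lost in the pyranone, so either isomer serves.

**Route**

Step 1
Reactants: 1 phloroglucinol; 2 isobutyryl chloride
Product: 3 1-(2,4,6-trihydroxyphenyl)-2-methylpropan-1-one
Conditions: AlCl3 (3.5 equiv), CH2Cl2–MeNO2, 0 °C → 40 °C; aq. HCl
Reagents that add atoms: none
Why: Friedel–Crafts acylation of the symmetrical, strongly activated ring should stop after one acyl group, because the chelated aryl ketone deactivates the ring.

Step 2
Reactants: 3 1-(2,4,6-trihydroxyphenyl)-2-methylpropan-1-one; 4 prenyl bromide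
Product: 5 1-[2,4,6-trihydroxy-3-(3-methylbut-2-en-1-yl)phenyl]-2-methylpropan-1-one
Conditions: 4 (1.0 equiv), aq. KOH (10%), 0 °C; dil. HCl; chromatography
Reagents that add atoms: none
Why: C-allylation of the ambident phloroglucinol phenoxide in water is the known way to mono-prenyl acylphloroglucinols; the bis-prenylated by-product is separated.

Step 3
Reactants: 5 1-[2,4,6-trihydroxy-3-(3-methylbut-2-en-1-yl)phenyl]-2-methylpropan-1-one
Product: 6 1-[2,4,6-tris(benzyloxy)-3-(3-methylbut-2-en-1-yl)phenyl]-2-methylpropan-1-one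
Conditions: BnBr (3.6 equiv), K2CO3, Bu4NI (cat.), DMF, 70 °C
Reagents that add atoms: benzyl bromide, BrCc1ccccc1
Why: Williamson etherification in a dipolar aprotic solvent alkylates the phenoxides at oxygen; full masking shields the ring from the oxidant and keeps any phenoxide from opening the epoxide too early.

Step 4
Reactants: 6 1-[2,4,6-tris(benzyloxy)-3-(3-methylbut-2-en-1-yl)phenyl]-2-methylpropan-1-one
Product: 7 1-[2,4,6-tris(benzyloxy)-3-{[(2S)-3,3-dimethyloxiran-2-yl]methyl}phenyl]-2-methylpropan-1-one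
Conditions: ent-Shi ketone (1,2:4,5-di-O-isopropylidene-β-L-erythro-2,3-hexodiulo-2,6-pyranose, 30 mol%), Oxone (2KHSO5·KHSO4·K2SO4), K2CO3, Bu4NHSO4 (cat.), MeCN–CH2(OMe)2, aq. Na2B4O7 buffer (pH 10.5), 0 °C
Reagents that add atoms: Oxone (potassium peroxymonosulfate), [K+].[O-]S(=O)(=O)OO
Why: Shi asymmetric epoxidation of a trisubstituted alkene; the chiral dioxirane of the L-series ketone should deliver oxygen through the spiro transition state to the face that gives the (S)-epoxide, and benzyl ethers are inert at this pH.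

Step 5
Reactants: 7 1-[2,4,6-tris(benzyloxy)-3-{[(2S)-3,3-dimethyloxiran-2-yl]methyl}phenyl]-2-methylpropan-1-one
Product: 9 1-[(2R)-4,6-dihydroxy-2-(2-hydroxypropan-2-yl)-2,3-dihydro-1-benzofuran-5-yl]-2-methylpropan-1-one, via triol epoxide 8 (not isolated)
Conditions: H2 (1 atm), 10% Pd/C, EtOAc, rt; filter; then K2CO3 (1 equiv), MeOH, 0 °C → rt
Reagents that add atoms: none
Why: Neutral hydrogenolysis frees all three phenols without touching the homobenzylic epoxide; base then forms the monoanion at the most acidic oxygen (para to the ketone, not hydrogen-bonded), which opens the epoxide 5-exo-tet at the secondary carbon with inversion, turning the (S)-epoxide into the (2R)-dihydrobenzofuran.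

Step 6
Reactants: 9 1-[(2R)-4,6-dihydroxy-2-(2-hydroxypropan-2-yl)-2,3-dihydro-1-benzofuran-5-yl]-2-methylpropan-1-one
Product: 11 (2R)-4,6-dihydroxy-2-(2-hydroxypropan-2-yl)-5-(2-methylpropanoyl)-2,3-dihydro-1-benzofuran-7-carbaldehyde, via iminium chloride 10 (not isolated)
Conditions: POCl3 (2.5 equiv), DMF, EtOAc, 0 °C → rt; then H2O, NaOAc; aq. K2CO3–MeOH, rt; dil. HCl
Reagents that add atoms: N,N-dimethylformamide, CN(C)C=O; water, O
Why: Vilsmeier–Haack formylation at C7, the only free position of the phloroglucinol ring; the hindered tertiary alcohol can at most be O-formylated, and the mild basic work-up would cleave such a formate.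

Step 7
Reactants: 11 (2R)-4,6-dihydroxy-2-(2-hydroxypropan-2-yl)-5-(2-methylpropanoyl)-2,3-dihydro-1-benzofuran-7-carbaldehyde
Product: 12 (2R)-7-formyl-2-(2-hydroxypropan-2-yl)-5-(2-methylpropanoyl)-2,3-dihydro-1-benzofuran-4,6-diyl diacetate
Conditions: Ac2O (2.4 equiv), Et3N, DMAP (5 mol%), CH2Cl2, 0 °C
Reagents that add atoms: acetic anhydride, CC(=O)OC(C)=O
Why: Base-catalysed O-acetylation takes the two phenoxides far faster than the tertiary alcohol; acetylating before the malonyl unit is built prevents the coumarin-type lactonisation that an ortho-hydroxy aldehyde would undergo in step 9.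

Step 8
Reactants: 12 (2R)-7-formyl-2-(2-hydroxypropan-2-yl)-5-(2-methylpropanoyl)-2,3-dihydro-1-benzofuran-4,6-diyl diacetate
Product: 14 (2R)-7-formyl-5-(2-methylpropanoyl)-2-(prop-1-en-2-yl)-2,3-dihydro-1-benzofuran-4,6-diyl diacetate, via sulfamate salt 13 (not isolated)
Conditions: methyl N-(triethylammoniosulfonyl)carbamate (Burgess reagent, 2 equiv), PhMe–THF, rt → 60 °C
Reagents that add atoms: none
Why: Burgess dehydration by syn elimination of the sulfamate ester should favour the six methyl hydrogens over the single C2 hydrogen (elimination away from oxygen); the β-oxygen disfavours a free cation, so C2 should keep its configuration.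

Step 9
Reactants: 14 (2R)-7-formyl-5-(2-methylpropanoyl)-2-(prop-1-en-2-yl)-2,3-dihydro-1-benzofuran-4,6-diyl diacetate; 15 Meldrum's acid
Product: 17 5-{[(2R)-4,6-diacetoxy-5-(2-methylpropanoyl)-2-(prop-1-en-2-yl)-2,3-dihydro-1-benzofuran-7-yl]methyl}-2,2-dimethyl-1,3-dioxane-4,6-dione, via alkylidene Meldrum's acid 16 (not isolated)
Conditions: 15 (1.1 equiv), diethyl 2,6-dimethyl-1,4-dihydropyridine-3,5-dicarboxylate (Hantzsch ester, 1.1 equiv), L-proline (10 mol%), CH2Cl2, rt
Reagents that add atoms: none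
Why: Knoevenagel condensation followed by conjugate transfer hydrogenation with the Hantzsch ester (organocatalytic reductive alkylation) runs without strong base, so the aryl acetates stay on and the C5–H acid is never deprotonated next to them.

Step 10
Reactants: 17 5-{[(2R)-4,6-diacetoxy-5-(2-methylpropanoyl)-2-(prop-1-en-2-yl)-2,3-dihydro-1-benzofuran-7-yl]methyl}-2,2-dimethyl-1,3-dioxane-4,6-dione
Product: 18 2-{[(2R)-4,6-diacetoxy-5-(2-methylpropanoyl)-2-(prop-1-en-2-yl)-2,3-dihydro-1-benzofuran-7-yl]methyl}propanedioic acid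
Conditions: H2O–1,4-dioxane (1:1), HCl to pH 2, 40 °C
Reagents that add atoms: water, O
Why: Hydrolysis of the cyclic acylal by water attack on the un-ionised dioxanedione should be faster than aryl acetate hydrolysis, which is near its rate minimum at pH 2; the alkene, deactivated by the allylic oxygen, should not hydrate.

Step 11
Reactants: 18 2-{[(2R)-4,6-diacetoxy-5-(2-methylpropanoyl)-2-(prop-1-en-2-yl)-2,3-dihydro-1-benzofuran-7-yl]methyl}propanedioic acid
Product: 19 2-{[(2R)-4,6-diacetoxy-5-(2-methylpropanoyl)-2-(prop-1-en-2-yl)-2,3-dihydro-1-benzofuran-7-yl]methyl}propanedioyl dichloride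
Conditions: 1-chloro-N,N,2-trimethylprop-1-en-1-amine (2.2 equiv), CH2Cl2, 0 °C → rt; concentrate, use at once
Reagents that add atoms: 1-chloro-N,N,2-trimethylprop-1-en-1-amine (Ghosez's reagent), CC(C)=C(Cl)N(C)C
Why: Acid chloride formation with an α-chloroenamine is neutral and releases no free HCl, which spares the isopropenyl group and the allylic aryl ether.

Step 12
Reactants: 20 pentan-3-one
Product: 21 (Z)-trimethyl(pent-2-en-3-yloxy)silane
Conditions: Me3SiOTf, Et3N, Et2O, 0 °C → rt; pentane extraction, distillation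
Reagents that add atoms: trimethylsilyl trifluoromethanesulfonate, C[Si](C)(C)OS(=O)(=O)C(F)(F)F
Why: Soft enolisation and O-silylation of a symmetrical ketone can give only one constitution of enol silane, mainly as the Z isomer.

Step 13
Reactants: 19 2-{[(2R)-4,6-diacetoxy-5-(2-methylpropanoyl)-2-(prop-1-en-2-yl)-2,3-dihydro-1-benzofuran-7-yl]methyl}propanedioyl dichloride; 21 (Z)-trimethyl(pent-2-en-3-yloxy)silane
Product: 23 (2R)-7-[(6-ethyl-4-hydroxy-5-methyl-2-oxo-2H-pyran-3-yl)methyl]-5-(2-methylpropanoyl)-2-(prop-1-en-2-yl)-2,3-dihydro-1-benzofuran-4,6-diyl diacetate, via dioxo acid chloride 22 (not isolated)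
Conditions: 21 (2.3 equiv), Et2O–CH2Cl2, −78 °C → rt; then H2O
Reagents that add atoms: none
Why: One acid chloride of 19 (or the chlorocarbonyl ketene it gives by loss of HCl) acylates 21 at carbon with loss of Me3SiCl and forms the pyranone C4–C5 bond in 22; the ethyl ketone of 22 then enolises, its enol oxygen attacks the remaining acid chloride to form the O1–C2 bond, and tautomerisation gives the 4-hydroxy-2-pyranone. The closest known reaction type is the synthesis of 4-hydroxy-2-pyranones from malonyl dichlorides and ketone silyl enol ethers. The one ring that closes is the pyranone, by 6-exo-trig attack of oxygen at the acyl carbon. No stereocentre is formed in 23, since the two sp3 centres of 22 become sp2, and C2 of the dihydrofuran is not touched. The step needs the acid chlorides to react with the enol silane and not with the arene oxygens, which the two acetates and the low temperature secure, while the symmetry of pentan-3-one leaves only one substitution pattern. The second equivalent of 21 takes up the HCl as Me3SiCl and pentan-3-one, which protects the isopropenyl group.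

Step 14
Reactants: 23 (2R)-7-[(6-ethyl-4-hydroxy-5-methyl-2-oxo-2H-pyran-3-yl)methyl]-5-(2-methylpropanoyl)-2-(prop-1-en-2-yl)-2,3-dihydro-1-benzofuran-4,6-diyl diacetate
Product: 24 1-[(2R)-7-[(6-ethyl-4-hydroxy-5-methyl-2-oxo-2H-pyran-3-yl)methyl]-4,6-dihydroxy-2-(prop-1-en-2-yl)-2,3-dihydro-1-benzofuran-5-yl]-2-methylpropan-1-one
Conditions: K2CO3, MeOH, 0 °C → rt; aq. citric acid
Reagents that add atoms: none
Why: Base-catalysed methanolysis (transesterification) removes the two activated aryl acetates; the pyranone is present as its unreactive oxido anion and the stereocentre is not affected by base.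

**Compound list**
1 | phloroglucinol (benzene-1,3,5-triol) | Oc1cc(O)cc(O)c1 | starting material
2 | isobutyryl chloride | CC(C)C(Cl)=O | starting material
3 | 1-(2,4,6-trihydroxyphenyl)-2-methylpropan-1-one | CC(C)C(=O)c1c(O)cc(O)cc1O | intermediate
4 | prenyl bromide (1-bromo-3-methylbut-2-ene) | CC(C)=CCBr | starting material
5 | 1-[2,4,6-trihydroxy-3-(3-methylbut-2-en-1-yl)phenyl]-2-methylpropan-1-one | CC(C)C(=O)c1c(O)cc(O)c(CC=C(C)C)c1O | intermediate
6 | 1-[2,4,6-tris(benzyloxy)-3-(3-methylbut-2-en-1-yl)phenyl]-2-methylpropan-1-one | CC(C)C(=O)c1c(OCc2ccccc2)cc(OCc2ccccc2)c(CC=C(C)C)c1OCc1ccccc1 | intermediate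
7 | 1-[2,4,6-tris(benzyloxy)-3-{[(2S)-3,3-dimethyloxiran-2-yl]methyl}phenyl]-2-methylpropan-1-one | CC(C)C(=O)c1c(OCc2ccccc2)cc(OCc2ccccc2)c(C[C@@H]2OC2(C)C)c1OCc1ccccc1 | intermediate
8 | 1-[3-{[(2S)-3,3-dimethyloxiran-2-yl]methyl}-2,4,6-trihydroxyphenyl]-2-methylpropan-1-one (not isolated) | CC(C)C(=O)c1c(O)cc(O)c(C[C@@H]2OC2(C)C)c1O | intermediate
9 | 1-[(2R)-4,6-dihydroxy-2-(2-hydroxypropan-2-yl)-2,3-dihydro-1-benzofuran-5-yl]-2-methylpropan-1-one | CC(C)(O)[C@H]1Cc2c(O)c(C(=O)C(C)C)c(O)cc2O1 | intermediate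
10 | N-{[(2R)-4,6-dihydroxy-2-(2-hydroxypropan-2-yl)-5-(2-methylpropanoyl)-2,3-dihydro-1-benzofuran-7-yl]methylidene}-N-methylmethanaminium chloride (not isolated) | CC(C)(O)[C@H]1Cc2c(O)c(C(=O)C(C)C)c(O)c(C=[N+](C)C)c2O1.[Cl-] | intermediate
11 | (2R)-4,6-dihydroxy-2-(2-hydroxypropan-2-yl)-5-(2-methylpropanoyl)-2,3-dihydro-1-benzofuran-7-carbaldehyde | CC(C)(O)[C@H]1Cc2c(O)c(C(=O)C(C)C)c(O)c(C=O)c2O1 | intermediate
12 | (2R)-7-formyl-2-(2-hydroxypropan-2-yl)-5-(2-methylpropanoyl)-2,3-dihydro-1-benzofuran-4,6-diyl diacetate | CC(C)(O)[C@H]1Cc2c(OC(C)=O)c(C(=O)C(C)C)c(OC(C)=O)c(C=O)c2O1 | intermediate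
13 | triethylammonium N-(methoxycarbonyl)sulfamate ester of 12 at the tertiary oxygen (not isolated) | COC(=O)[N-]S(=O)(=O)OC(C)(C)[C@H]1Cc2c(OC(C)=O)c(C(=O)C(C)C)c(OC(C)=O)c(C=O)c2O1.CC[NH+](CC)CC | intermediate
14 | (2R)-7-formyl-5-(2-methylpropanoyl)-2-(prop-1-en-2-yl)-2,3-dihydro-1-benzofuran-4,6-diyl diacetate | C=C(C)[C@H]1Cc2c(OC(C)=O)c(C(=O)C(C)C)c(OC(C)=O)c(C=O)c2O1 | intermediate
15 | Meldrum's acid (2,2-dimethyl-1,3-dioxane-4,6-dione) | CC1(C)OC(=O)CC(=O)O1 | starting material
16 | 5-{[(2R)-4,6-diacetoxy-5-(2-methylpropanoyl)-2-(prop-1-en-2-yl)-2,3-dihydro-1-benzofuran-7-yl]methylidene}-2,2-dimethyl-1,3-dioxane-4,6-dione (not isolated) | C=C(C)[C@H]1Cc2c(OC(C)=O)c(C(=O)C(C)C)c(OC(C)=O)c(C=C3C(=O)OC(C)(C)OC3=O)c2O1 | intermediate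
17 | 5-{[(2R)-4,6-diacetoxy-5-(2-methylpropanoyl)-2-(prop-1-en-2-yl)-2,3-dihydro-1-benzofuran-7-yl]methyl}-2,2-dimethyl-1,3-dioxane-4,6-dione | C=C(C)[C@H]1Cc2c(OC(C)=O)c(C(=O)C(C)C)c(OC(C)=O)c(CC3C(=O)OC(C)(C)OC3=O)c2O1 | intermediate
18 | 2-{[(2R)-4,6-diacetoxy-5-(2-methylpropanoyl)-2-(prop-1-en-2-yl)-2,3-dihydro-1-benzofuran-7-yl]methyl}propanedioic acid | C=C(C)[C@H]1Cc2c(OC(C)=O)c(C(=O)C(C)C)c(OC(C)=O)c(CC(C(=O)O)C(=O)O)c2O1 | intermediate
19 | 2-{[(2R)-4,6-diacetoxy-5-(2-methylpropanoyl)-2-(prop-1-en-2-yl)-2,3-dihydro-1-benzofuran-7-yl]methyl}propanedioyl dichloride | C=C(C)[C@H]1Cc2c(OC(C)=O)c(C(=O)C(C)C)c(OC(C)=O)c(CC(C(Cl)=O)C(Cl)=O)c2O1 | intermediate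
20 | pentan-3-one | CCC(=O)CC | starting material
21 | (Z)-trimethyl(pent-2-en-3-yloxy)silane | C/C=C(/CC)O[Si](C)(C)C | intermediate
22 | 2-{[(2R)-4,6-diacetoxy-5-(2-methylpropanoyl)-2-(prop-1-en-2-yl)-2,3-dihydro-1-benzofuran-7-yl]methyl}-4-methyl-3,5-dioxoheptanoyl chloride, mixture of diastereomers (not isolated) | C=C(C)[C@H]1Cc2c(OC(C)=O)c(C(=O)C(C)C)c(OC(C)=O)c(CC(C(Cl)=O)C(=O)C(C)C(=O)CC)c2O1 | intermediate
23 | (2R)-7-[(6-ethyl-4-hydroxy-5-methyl-2-oxo-2H-pyran-3-yl)methyl]-5-(2-methylpropanoyl)-2-(prop-1-en-2-yl)-2,3-dihydro-1-benzofuran-4,6-diyl diacetate | C=C(C)[C@H]1Cc2c(OC(C)=O)c(C(=O)C(C)C)c(OC(C)=O)c(Cc3c(O)c(C)c(CC)oc3=O)c2O1 | intermediate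
24 | 1-[(2R)-7-[(6-ethyl-4-hydroxy-5-methyl-2-oxo-2H-pyran-3-yl)methyl]-4,6-dihydroxy-2-(prop-1-en-2-yl)-2,3-dihydro-1-benzofuran-5-yl]-2-methylpropan-1-one | C=C(C)[C@H]1Cc2c(O)c(C(=O)C(C)C)c(O)c(Cc3c(O)c(C)c(CC)oc3=O)c2O1 | target

**Step count**
Total steps: 14. Longest linear sequence: 13 (steps 1 to 11, 13 and 14); step 12 is a one-step side branch.

**Steps most likely to fail**

Step 13. The dichloride may be lost before C-acylation, through O-acylation of the enol silane, ketene dimerisation, or attack of an ortho acetate oxygen on the acid chloride with lactonisation. The fallback sets out from aldehyde 14 and enol silane 21 and comes back at 23. Enol silane 21 and malonyl dichloride (ClC(=O)CC(Cl)=O; Et2O, −78 °C → rt) should give 6-ethyl-4-hydroxy-5-methyl-2H-pyran-2-one F1. Aldehyde 14, F1 and the Hantzsch ester with L-proline (cat.) in CH2Cl2 should then condense at pyranone C3 to the 3-arylidenepyran-2,4-dione F2, which is reduced in the same flask by hydride transfer to 23. This reductive alkylation of 4-hydroxypyranones with aldehydes is known chemistry, and it keeps the bridge carbon bonded to the arene from the start.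

Step 10. An aryl acetate may hydrolyse before the acylal opens, and the freed ortho phenol would then lactonise onto the malonyl unit. The fallback sets out from 14 and comes back at 18. Knoevenagel condensation of 14 with bis(2,2,2-trichloroethyl) malonate (piperidinium acetate cat., PhMe, 4 Å sieves) should give the arylidene bis(2,2,2-trichloroethyl) malonate F3. Zn dust in AcOH–THF at rt should then reduce the arylidene double bond and remove both trichloroethyl esters by reductive β-elimination, giving diacid 18 without any hydrolysis.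

Step 8. The sulfamate may eliminate towards the C2 hydrogen, giving an enol ether that aromatises to the 2-isopropylbenzofuran and destroys the stereocentre. The fallback sets out from 3 and comes back at 14, and it forms the alkene and the C2–O bond together, so the alkene position is fixed by construction. C-alkylation of 3 with (E)-4-bromo-2-methylbut-2-en-1-yl methyl carbonate (COC(=O)OC/C(C)=C/CBr; aq. KOH, 0 °C, as in step 2) should give the allylic methyl carbonate F4. Pd2(dba)3·CHCl3 with the Trost bisphosphine ligand (the enantiomer to be fixed on a model phenol so that the 2R ring forms) in CH2Cl2 should ionise F4 to an allyl complex of divalent palladium from the zerovalent catalyst. The para phenoxide then attacks the internal allyl terminus and closes the ring to the (2R)-isopropenyl dihydrobenzofuran diphenol F5. Vilsmeier–Haack formylation (POCl3, DMF, 0 °C) should give the 7-carbaldehyde F6, and acetylation (Ac2O, Et3N, DMAP) leads to 14.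

**Further compounds**
F1 | step 13 | 6-ethyl-4-hydroxy-5-methyl-2H-pyran-2-one | CCc1oc(=O)cc(O)c1C
F2 | step 13 | (2R)-7-[(6-ethyl-5-methyl-2,4-dioxo-2H-pyran-3(4H)-ylidene)methyl]-5-(2-methylpropanoyl)-2-(prop-1-en-2-yl)-2,3-dihydro-1-benzofuran-4,6-diyl diacetate | C=C(C)[C@H]1Cc2c(OC(C)=O)c(C(=O)C(C)C)c(OC(C)=O)c(C=C3C(=O)OC(CC)=C(C)C3=O)c2O1
F3 | step 10 | bis(2,2,2-trichloroethyl) 2-{[(2R)-4,6-diacetoxy-5-(2-methylpropanoyl)-2-(prop-1-en-2-yl)-2,3-dihydro-1-benzofuran-7-yl]methylidene}propanedioate | C=C(C)[C@H]1Cc2c(OC(C)=O)c(C(=O)C(C)C)c(OC(C)=O)c(C=C(C(=O)OCC(Cl)(Cl)Cl)C(=O)OCC(Cl)(Cl)Cl)c2O1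
F4 | step 8 | methyl (2E)-2-methyl-4-[2,4,6-trihydroxy-3-(2-methylpropanoyl)phenyl]but-2-en-1-yl carbonate | CC(C)C(=O)c1c(O)cc(O)c(C/C=C(\C)COC(=O)OC)c1O
F5 | step 8 | 1-[(2R)-4,6-dihydroxy-2-(prop-1-en-2-yl)-2,3-dihydro-1-benzofuran-5-yl]-2-methylpropan-1-one | C=C(C)[C@H]1Cc2c(O)c(C(=O)C(C)C)c(O)cc2O1
F6 | step 8 | (2R)-4,6-dihydroxy-5-(2-methylpropanoyl)-2-(prop-1-en-2-yl)-2,3-dihydro-1-benzofuran-7-carbaldehyde | C=C(C)[C@H]1Cc2c(O)c(C(=O)C(C)C)c(O)c(C=O)c2O1
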